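Should the next run carry more free catalyst? Free catalyst multiplies the rate of both couplings, and the impurity destroys it one for one, so the choice hangs on how much stands free at the mark of 10% conversion.

left-handed substrate 0.50 M; gas 26 mM (held); free catalyst 2.1 mM; impurity 1.3 mM; right-handed substrate 0.50 M

    coupling partner + free catalyst + left-handed substrate → free catalyst + left-handed product (k1 = 17 /M²/s)
    coupling partner + free catalyst + right-handed substrate → free catalyst + right-handed product (k2 = 8.5 /M²/s)
    free catalyst + impurity → spent catalyst (k3 = 5.2 /M/s)
    gas ⇌ coupling partner, rate k4*(csat - [coupling partner]) (k4 = 0.12 /s, csat = 26 mM)

* the form that holds most of the catalyst when 10% of the left-handed substrate and right-handed substrate together are converted (free catalyst / spent catalyst)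
* its share of the catalyst then
* apparent order in free catalyst when 10% of the left-handed substrate and right-handed substrate together are converted (percent change of the rate of making left-handed product for one percent more free catalyst charged)

My reckoning uses the mean substrate of each hand up to the mark, which gives a coupling coefficient κ. W is what stays free once the impurity is gone. The coupling partner, B, stands where transfer matches use:

κ = (17 /M²/s + 8.5 /M²/s) × 0.475 M = 12.1 /M/s

W = 2.1 mM − 1.3 mM = 0.800 mM

B = 26 mM × 0.12 /s / (0.12 /s + κW) = 24.1 mM

Free catalyst enters the loss of impurity and the conversion of substrate alike. Dividing one by the other removes it, and the clock too. With x = 0.100 M converted, Y is the impurity left at the mark: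

ln(charged impurity / Y) = 5.2 /M/s × x / (κB) = 1.78, so Y = 0.218 mM

F = W + Y = 1.02 mM

This free pool at the mark is W plus as much free catalyst as the impurity left at the mark can still destroy. Y does not depend on the charge, B apart, so added catalyst stays free in full. One percent more charge therefore raises F by 2.06 percent, and the falling coupling partner trims the rate's order to 1.87. Spent catalyst holds 51.4%, more than free catalyst. The next run should carry more free catalyst, since the rate rises faster than the charge.

The forecast also names spent catalyst, at 53%, a little above this reckoning, with order 1.9, since “the impurity removes a roughly fixed amount of catalyst”.

The simulation gives spent catalyst at 53.2% and order 1.9, with 46.8% of the catalyst free at 0.0804 h.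

In this flask the impurity consumed free catalyst while it lasted: by 0.300 h it stood at 0.429% of its charge, with free catalyst at 38.4% of the catalyst charged, just above the 38.1% that W gives. Both couplings ran on, and free catalyst still held 38.1% of the catalyst charged at 3.00 h, when 2.3% of the charged left-handed substrate and 15% of the charged right-handed substrate remained. With twice the charge, the same Y gives a free pool of 3.12 mM, and the trim by the coupling partner brings the reckoned rate factor to 2.57. The run with twice the free catalyst gave a factor of 2.61.

The numbers of this flask are invented; the rest is arithmetic.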